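Labdane numbering is used throughout. The retrosynthesis first cuts the O15 and O19 acyl bonds. The C20 methyl is then traced back to a cyclopropane (C10–C20 kept, C1–C20 temporary), and both bonds are cut to CH2 plus a 20-nor Δ1(10)-octalin-2β-ol. Ring B is cut at C5–C6 and C9–C10 (Diels–Alder), and C4–C18 goes back to a Birch methylation.
Forward: ring A comes from benzoic acid (steps 1–7), and the diene with the complete side chain from geraniol (steps 8–11). Ring B closes in step 12. The three-membered ring closes in step 16 and is reopened at C1–C20 in step 21. Both esters are put on in between, while C2 is a ketone.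
Enabling feature: the ring-fusion carbon C10 carries the β-methyl C20 and lies 1,3 to the oxygen on C2 of ring A, with C1 between them. A 2β-alcohol can therefore steer CH2 onto C1=C10, and the derived C2 ketone can later break C1–C20 alone.
Stereochemistry: C4 and the 2β-oxygen come from an enantioselective desymmetrising bromolactonisation, and C5 and C9 from an endo, β-face Diels–Alder reaction. C10 comes from the hydroxyl-directed methylene transfer, the 2α-OH from a thermodynamically controlled ketyl reduction, and the E C13=C14 alkene from geraniol.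

Key step: step 16

Assumption: (DHQD)2PHAL is taken to give lactone 4 in the absolute sense drawn. Should a first run give the antipode, the pseudo-enantiomeric (DHQ)2PHAL takes its place and nothing else changes.
Abbreviations: TBS = tert-butyldimethylsilyl, TBDPS = tert-butyldiphenylsilyl, α/β = below/above the decalin plane as usually drawn.

Step 1
Reactants: 1 benzoic acid
Product: 3 1-methylcyclohexa-2,5-diene-1-carboxylic acid, via dilithium dienediolate 2 (not isolated)
Conditions: Li, NH3(l), THF, −78 °C; then MeI; aq. HCl work-up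
Reagents that add atoms: iodomethane, CI
Why: Birch reductive alkylation: the carboxylate steers 1,4-reduction to the cross-conjugated dienediolate 2, which iodomethane alkylates at the ipso carbon, so the quaternary but still prochiral C4 with C18 and C19 is made in one flask.

Step 2
Reactants: 3 1-methylcyclohexa-2,5-diene-1-carboxylic acid
Product: 4 (1S,5S,8S)-8-bromo-1-methyl-6-oxabicyclo[3.2.1]oct-2-en-7-one
Conditions: NBS, (DHQD)2PHAL (10 mol %), CHCl3–hexane, −40 °C; recrystallisation
Reagents that add atoms: N-bromosuccinimide, O=C1CCC(=O)N1Br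
Why: Catalytic enantioselective desymmetrising bromolactonisation of a cyclohexa-2,5-diene-1-carboxylic acid: the alkaloid-bound bromenium ion picks one of the two enantiotopic alkenes and the carboxylate opens it anti at the distal carbon C2, which fixes C4 and forces the C2–O bond cis to C19 because the lactone can bridge one face only; the crystalline product can be enriched by recrystallisation.

Step 3
Reactants: 4 bromolactone
Product: 5 (1S,5S)-1-methyl-6-oxabicyclo[3.2.1]oct-2-en-7-one
Conditions: Bu3SnH, AIBN (cat.), toluene, 80 °C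
Reagents that add atoms: none
Why: Tin hydride radical chain dehalogenation removes the C3 bromine, whose stereocentre is not needed, and leaves lactone, alkene, C2 and C4 untouched.

Step 4
Reactants: 5 unsaturated lactone
Product: 6 (1S,5S)-5-(hydroxymethyl)-5-methylcyclohex-3-en-1-ol
Conditions: LiAlH4, THF, 0 °C → rt; aqueous work-up
Reagents that add atoms: none
Why: Hydride reduction of the lactone frees C19H2OH and the 2β-alcohol without touching the C–O bond at C2, so the cis relation of O2 and C19 is kept.

Step 5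
Reactants: 6 cis-diol
Product: 7 (1S,5S)-5-[(TBDPS-oxy)methyl]-5-methylcyclohex-3-en-1-ol
Conditions: TBDPSCl (1.05 equiv), imidazole, CH2Cl2, 0 °C
Reagents that add atoms: tert-butyl(chloro)diphenylsilane, CC(C)(C)[Si](Cl)(c1ccccc1)c1ccccc1
Why: Chemoselective silylation: the bulky chlorosilane reacts with the primary (neopentyl) hydroxyl well before the secondary one.

Step 6
Reactants: 7 mono-TBDPS ether
Product: 8 (1S,5S)-1-(TBS-oxy)-5-[(TBDPS-oxy)methyl]-5-methylcyclohex-3-ene
Conditions: TBSOTf, 2,6-lutidine, CH2Cl2, −78 → 0 °C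
Reagents that add atoms: tert-butyldimethylsilyl triflate, CC(C)(C)[Si](C)(C)OS(=O)(=O)C(F)(F)F
Why: A silyl triflate with a hindered pyridine base silylates the remaining secondary alcohol and installs a group that can later be removed in the presence of TBDPS ethers.

Step 7
Reactants: 8 bis-silyl ether
Product: 9 (4S,6R)-6-(TBS-oxy)-4-[(TBDPS-oxy)methyl]-4-methylcyclohex-2-en-1-one
Conditions: Rh2(cap)4 (cap = caprolactamate, 1 mol %), t-BuOOH, K2CO3 (0.5 equiv), CH2Cl2, rt
Reagents that add atoms: tert-butyl hydroperoxide, CC(C)(C)OO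
Why: Catalytic allylic C–H oxidation with tert-butyl hydroperoxide: C1H2 is the only allylic methylene because the other allylic carbon C4 is quaternary, and the allyl radical is trapped at its less crowded C1 end, which gives the C1 ketone conjugated with C5=C10.

Step 8
Reactants: 10 geraniol
Product: 11 geranyl TBDPS ether
Conditions: TBDPSCl, imidazole, CH2Cl2, 0 °C → rt
Reagents that add atoms: tert-butyl(chloro)diphenylsilane, CC(C)(C)[Si](Cl)(c1ccccc1)c1ccccc1
Why: Standard silylation of a primary allylic alcohol; the E C13=C14 alkene of the target comes unchanged from geraniol.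

Step 9
Reactants: 11 geranyl TBDPS ether
Product: 12 (2E,6E)-8-(TBDPS-oxy)-2,6-dimethylocta-2,6-dien-1-ol
Conditions: SeO2 (10 mol %), t-BuOOH, salicylic acid (10 mol %), CH2Cl2, 0 °C → rt
Reagents that add atoms: tert-butyl hydroperoxide, CC(C)(C)OO
Why: Selenium dioxide allylic oxidation (ene reaction, then [2,3]-shift) of the terminal gem-dimethyl alkene is known to hydroxylate the E methyl group selectively, and any over-oxidised aldehyde 13 is simply carried into the next step.

Step 10
Reactants: 12 allylic alcohol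
Product: 13 (2E,6E)-8-(TBDPS-oxy)-2,6-dimethylocta-2,6-dienal
Conditions: MnO2 (activated), CH2Cl2, rt
Reagents that add atoms: none
Why: MnO2 oxidises the allylic alcohol to the enal without E/Z scrambling.

Step 11
Reactants: 13 enal
Product: 14 (2E,6E)-1-(TBDPS-oxy)-3,7-dimethylnona-2,6,8-triene
Conditions: Ph3PCH3Br, NaHMDS, THF, 0 °C; then 13, −78 °C → rt
Reagents that add atoms: methyltriphenylphosphonium bromide, C[P+](c1ccccc1)(c1ccccc1)c1ccccc1.[Br-]
Why: Wittig methylenation turns the enal into the E-configured diene C6=C7–C8=C9, the ylide carbon becoming C6.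

Step 12
Reactants: 9 ring A enone; 14 triene
Product: 15 2β-(TBS-oxy)-15,19-bis(TBDPS-oxy)-20-nor-5αH,9αH,10αH-labda-7,13E-dien-1-one (cis-fused)
Conditions: EtAlCl2 (0.5 equiv), 14 (2 equiv), toluene–CH2Cl2, −20 °C → rt
Reagents that add atoms: none
Why: Lewis-acid-promoted intermolecular Diels–Alder reaction of a 4,4-disubstituted cyclohexenone: the cis O2/C19 pair holds both silyloxy arms equatorial and the C18 methyl axial on the α-face so that the diene adds to the β-face, the unsubstituted terminus C6 bonds to the neopentyl C5 and the substituted C9 to C10 next to the carbonyl (ortho orientation, reinforced by sterics), and the endo transition state puts H5, H9 and H10 on one face, which sets C5 and C9 as in the target.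

Step 13
Reactants: 15 cis-decalone
Product: 17 2β-(TBS-oxy)-15,19-bis(TBDPS-oxy)-20-norlabda-1(10),7,13E-trien-1-yl triflate, via potassium enolate 16 (not isolated)
Conditions: KHMDS (1.1 equiv), THF, −78 °C; then PhNTf2, −78 → 0 °C
Reagents that add atoms: N-phenylbis(trifluoromethanesulfonimide), O=S(=O)(N(c1ccccc1)S(=O)(=O)C(F)(F)F)C(F)(F)F
Why: Kinetic enolisation of an α-silyloxy ketone takes place away from the oxygen-bearing carbon, here at the axial C10–H, and O-triflation of enolate 16 erases the C10 centre (any ring-fusion epimer of 15 converges) and marks the C1=C10 position.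

Step 14
Reactants: 17 enol triflate
Product: 18 2β-(TBS-oxy)-15,19-bis(TBDPS-oxy)-20-norlabda-1(10),7,13E-triene
Conditions: Pd(OAc)2 (5 mol %), PPh3 (10 mol %), HCO2H, Et3N, DMF, 60 °C
Reagents that add atoms: none
Why: Palladium-catalysed formate reduction of an enol triflate (oxidative addition, decarboxylation of the formate, reductive elimination) replaces OTf by H with the alkene position retained, and silyl ethers are not leaving groups for π-allyl formation.

Step 15
Reactants: 18 TBS ether
Product: 19 15,19-bis(TBDPS-oxy)-20-norlabda-1(10),7,13E-trien-2β-ol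
Conditions: HF·pyridine, pyridine, THF, 0 °C → rt
Reagents that add atoms: none
Why: Pyridine-buffered HF cleaves the TBS ether far faster than the two TBDPS ethers, and the nearly neutral medium avoids ionisation of the allylic C2–O bond.

Step 16
Reactants: 19 2β-hydroxy Δ1(10)-octalin
Product: 21 15,19-bis(TBDPS-oxy)-1β,20-cyclolabda-7,13E-dien-2β-ol (cyclopropane C1–C10–C20 on the β-face), via ethylzinc alkoxide 20 (not isolated)
Conditions: Et2Zn (3 equiv), CH2I2 (3 equiv), CH2Cl2, −20 → 0 °C; aq. NH4Cl
Reagents that add atoms: diiodomethane, ICI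
Why: Et2Zn first deprotonates the 2β-hydroxyl to the ethylzinc alkoxide 20, and the carbenoid EtZnCH2I made from further Et2Zn and CH2I2 aggregates with this alkoxide. The methylene group then passes to C1=C10 through a single cyclic transition state (Simmons–Smith reaction, Furukawa variant, as established for cyclohex-2-enols), so C1–C20 and C10–C20 form together and the three-membered ring closes by a suprafacial [2+1] addition and not by a stepwise closure. Both new stereocentres, C1 and C10, are controlled by the 2β-oxygen, which can reach only the β-face of the alkene, so C20 ends up trans to H5, which is the trans ring fusion of the target. The step needs chemoselectivity over the trisubstituted C7=C8 and C13=C14 alkenes: neither has a free hydroxyl within reach, O15 and O19 are masked as weakly coordinating TBDPS ethers, and the alkoxide-bound reagent reacts much faster than free carbenoid, so a small excess at low temperature should be enough. The axial C19 arm crowds the β-face, but its oxygen sits beside the zinc alkoxide and should help rather than hinder the delivery.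

Step 17
Reactants: 21 cyclopropyl carbinol
Product: 22 15,19-bis(TBDPS-oxy)-1β,20-cyclolabda-7,13E-dien-2-one
Conditions: Dess–Martin periodinane, CH2Cl2, 0 °C → rt
Reagents that add atoms: none
Why: Mild hypervalent-iodine oxidation gives the cyclopropyl ketone without acid strong enough to open the cyclopropylcarbinyl system.

Step 18
Reactants: 22 bis-TBDPS cyclopropyl ketone
Product: 23 15,19-dihydroxy-1β,20-cyclolabda-7,13E-dien-2-one
Conditions: Bu4NF, THF, rt; aqueous work-up
Reagents that add atoms: none
Why: Fluoride removes both TBDPS groups at once, and C2, held as a ketone, needs no protecting group of its own.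

Step 19
Reactants: 23 keto diol
Product: 24 19-hydroxy-2-oxo-1β,20-cyclolabda-7,13E-dien-15-yl methyl succinate
Conditions: methyl 4-chloro-4-oxobutanoate (1.05 equiv), pyridine, CH2Cl2, −20 °C
Reagents that add atoms: methyl 4-chloro-4-oxobutanoate, COC(=O)CCC(=O)Cl
Why: Selective acylation: the unhindered allylic primary O15–H reacts well before the axial neopentyl O19–H, which is flanked by C4 and the cyclopropane.

Step 20
Reactants: 24 mono-ester
Product: 25 19-(3-methylbutanoyloxy)-2-oxo-1β,20-cyclolabda-7,13E-dien-15-yl methyl succinate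
Conditions: isovaleryl chloride (2 equiv), Et3N, DMAP (cat.), CH2Cl2, rt
Reagents that add atoms: 3-methylbutanoyl chloride, CC(C)CC(=O)Cl
Why: DMAP-catalysed acylation of the only remaining hydroxyl is forcing enough for a neopentyl alcohol.

Step 21
Reactants: 25 cyclopropyl keto diester
Product: 26 19-(3-methylbutanoyloxy)-2-oxolabda-7,13E-dien-15-yl methyl succinate
Conditions: SmI2 (2.5 equiv), THF–DMPU, t-BuOH (2 equiv), −78 → 0 °C
Reagents that add atoms: none
Why: Single-electron reductive opening of a cyclopropyl ketone: the ketyl breaks the bond that lies parallel to its π-orbital, the exocyclic C1–C20 bond and not the in-ring C1–C10 bond, so strain release leaves C20 as the 10β-methyl, while isolated alkenes and unactivated esters are inert to SmI2.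

Step 22
Reactants: 26 2-ketone
Product: 27 methyl 2α-hydroxy-19-(3-methylbutanoyloxy)labda-7,13E-dien-15-yl succinate (target)
Conditions: SmI2 (4 equiv), H2O (excess), THF, 0 °C → rt
Reagents that add atoms: none
Why: Ketyl reduction with SmI2–H2O is protonated under product-stability control and should give the equatorial 2α-alcohol, whereas hydride reagents would be pushed to the α-face by the axial C19 and C20 groups and give the axial epimer; acyclic esters survive this reagent.

Compound list
1 | benzoic acid | OC(=O)c1ccccc1 | starting material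
2 | dilithium dienediolate of 1,4-dihydrobenzoic acid | [Li+].[Li+].[O-]C([O-])=C1C=CCC=C1 | intermediate
3 | 1-methylcyclohexa-2,5-diene-1-carboxylic acid | CC1(C=CCC=C1)C(=O)O | intermediate
4 | (1S,5S,8S)-8-bromo-1-methyl-6-oxabicyclo[3.2.1]oct-2-en-7-one | C[C@]12C=CC[C@H](OC1=O)[C@H]2Br | intermediate
5 | (1S,5S)-1-methyl-6-oxabicyclo[3.2.1]oct-2-en-7-one | C[C@]12C=CC[C@H](OC1=O)C2 | intermediate
6 | (1S,5S)-5-(hydroxymethyl)-5-methylcyclohex-3-en-1-ol | C[C@@]1(CO)C=CC[C@H](O)C1 | intermediate
7 | (1S,5S)-5-[(TBDPS-oxy)methyl]-5-methylcyclohex-3-en-1-ol | C[C@@]1(CO[Si](c2ccccc2)(c2ccccc2)C(C)(C)C)C=CC[C@H](O)C1 | intermediate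
8 | TBS ether of 7 | C[C@@]1(CO[Si](c2ccccc2)(c2ccccc2)C(C)(C)C)C=CC[C@H](O[Si](C)(C)C(C)(C)C)C1 | intermediate
9 | (4S,6R)-6-(TBS-oxy)-4-[(TBDPS-oxy)methyl]-4-methylcyclohex-2-en-1-one | C[C@@]1(CO[Si](c2ccccc2)(c2ccccc2)C(C)(C)C)C=CC(=O)[C@H](O[Si](C)(C)C(C)(C)C)C1 | intermediate
10 | geraniol | CC(C)=CCC/C(C)=C/CO | starting material
11 | geranyl TBDPS ether | CC(C)=CCC/C(C)=C/CO[Si](c1ccccc1)(c1ccccc1)C(C)(C)C | intermediate
12 | (2E,6E)-8-(TBDPS-oxy)-2,6-dimethylocta-2,6-dien-1-ol | OC/C(C)=C/CC/C(C)=C/CO[Si](c1ccccc1)(c1ccccc1)C(C)(C)C | intermediate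
13 | (2E,6E)-8-(TBDPS-oxy)-2,6-dimethylocta-2,6-dienal | O=C/C(C)=C/CC/C(C)=C/CO[Si](c1ccccc1)(c1ccccc1)C(C)(C)C | intermediate
14 | (2E,6E)-1-(TBDPS-oxy)-3,7-dimethylnona-2,6,8-triene | C=C/C(C)=C/CC/C(C)=C/CO[Si](c1ccccc1)(c1ccccc1)C(C)(C)C | intermediate
15 | cis-fused Diels–Alder ketone (2β-OTBS; 5αH,9αH,10αH) | CC(C)(C)[Si](c3ccccc3)(c3ccccc3)OC/C=C(\C)CC[C@H]1C(C)=CC[C@H]2[C@@](C)(CO[Si](c4ccccc4)(c4ccccc4)C(C)(C)C)C[C@@H](O[Si](C)(C)C(C)(C)C)C(=O)[C@@H]12 | intermediate
16 | potassium 1(10)-enolate of 15 | CC(C)(C)[Si](c3ccccc3)(c3ccccc3)OC/C=C(\C)CC[C@H]1C(C)=CC[C@H]2[C@@](C)(CO[Si](c4ccccc4)(c4ccccc4)C(C)(C)C)C[C@@H](O[Si](C)(C)C(C)(C)C)C([O-])=C12.[K+] | intermediate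
17 | 1(10)-enol triflate | CC(C)(C)[Si](c3ccccc3)(c3ccccc3)OC/C=C(\C)CC[C@H]1C(C)=CC[C@H]2[C@@](C)(CO[Si](c4ccccc4)(c4ccccc4)C(C)(C)C)C[C@@H](O[Si](C)(C)C(C)(C)C)C(OS(=O)(=O)C(F)(F)F)=C12 | intermediate
18 | 2β-OTBS 20-norlabda-1(10),7,13E-triene | CC(C)(C)[Si](c3ccccc3)(c3ccccc3)OC/C=C(\C)CC[C@H]1C(C)=CC[C@H]2[C@@](C)(CO[Si](c4ccccc4)(c4ccccc4)C(C)(C)C)C[C@@H](O[Si](C)(C)C(C)(C)C)C=C12 | intermediate
19 | 15,19-bis(TBDPS-oxy)-20-norlabda-1(10),7,13E-trien-2β-ol (key-step precursor) | CC(C)(C)[Si](c3ccccc3)(c3ccccc3)OC/C=C(\C)CC[C@H]1C(C)=CC[C@H]2[C@@](C)(CO[Si](c4ccccc4)(c4ccccc4)C(C)(C)C)C[C@@H](O)C=C12 | intermediate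
20 | ethylzinc 2β-alkoxide of 19 | CC(C)(C)[Si](c3ccccc3)(c3ccccc3)OC/C=C(\C)CC[C@H]1C(C)=CC[C@H]2[C@@](C)(CO[Si](c4ccccc4)(c4ccccc4)C(C)(C)C)C[C@@H](O[Zn]CC)C=C12 | intermediate
21 | 15,19-bis(TBDPS-oxy)-1β,20-cyclolabda-7,13E-dien-2β-ol (key-step product) | CC(C)(C)[Si](c3ccccc3)(c3ccccc3)OC/C=C(\C)CC[C@H]1C(C)=CC[C@H]2[C@@](C)(CO[Si](c4ccccc4)(c4ccccc4)C(C)(C)C)C[C@@H](O)[C@H]5C[C@@]125 | intermediate
22 | 15,19-bis(TBDPS-oxy)-1β,20-cyclolabda-7,13E-dien-2-one | CC(C)(C)[Si](c3ccccc3)(c3ccccc3)OC/C=C(\C)CC[C@H]1C(C)=CC[C@H]2[C@@](C)(CO[Si](c4ccccc4)(c4ccccc4)C(C)(C)C)CC(=O)[C@H]5C[C@@]125 | intermediate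
23 | 15,19-dihydroxy-1β,20-cyclolabda-7,13E-dien-2-one | OC/C=C(\C)CC[C@H]1C(C)=CC[C@H]2[C@@](C)(CO)CC(=O)[C@H]5C[C@@]125 | intermediate
24 | 15-(methyl succinate) of 23 | COC(=O)CCC(=O)OC/C=C(\C)CC[C@H]1C(C)=CC[C@H]2[C@@](C)(CO)CC(=O)[C@H]5C[C@@]125 | intermediate
25 | 15-(methyl succinate) 19-isovalerate of 23 | COC(=O)CCC(=O)OC/C=C(\C)CC[C@H]1C(C)=CC[C@H]2[C@@](C)(COC(=O)CC(C)C)CC(=O)[C@H]5C[C@@]125 | intermediate
26 | 2-oxolabda-7,13E-diene-15,19-diol 15-(methyl succinate) 19-isovalerate | COC(=O)CCC(=O)OC/C=C(\C)CC[C@H]1C(C)=CC[C@H]2[C@@](C)(COC(=O)CC(C)C)CC(=O)C[C@]12C | intermediate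
27 | CNP0118741.1, labda-7,13E-diene-2α,15,19-triol 15-(methyl succinate) 19-isovalerate | COC(=O)CCC(=O)OC/C=C(\C)CC[C@H]1C(C)=CC[C@H]2[C@@](C)(COC(=O)CC(C)C)C[C@H](O)C[C@]12C | target

Total steps: 22. Longest linear sequence: 18 steps (1–7, then 12–22).

Steps most likely to fail

Step 12. The cycloaddition may stall at the neopentyl C5 terminus while the Lewis acid slowly polymerises the triene or ionises its allylic silyl ether. Endo and facial control may also erode at the higher temperature then needed.
- The fallback builds ring B bond by bond and closes it by metathesis. It sets out from 9 and 11 and returns at 17.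
- Hosomi–Sakurai allylation of 9 (allyltrimethylsilane, TiCl4, CH2Cl2, −78 °C) should add the C6–C7 unit trans-diaxially to the C18 methyl and give the 5β-allyl ketone F1.
- In parallel, 11 is epoxidised at its terminal alkene (mCPBA) to the 6,7-epoxide F2 and cleaved (H5IO6) to (E)-6-(TBDPS-oxy)-4-methylhex-4-enal F3.
- The kinetic lithium enolate of F1 (LDA, C10H2 side) adds to F3 to give the aldol F4, which is dehydrated (MsCl, Et3N, then DBU) to the (E)-alkylidene ketone F5.
- Isopropenylmagnesium bromide with CuBr·SMe2 should add to C9 from the α-face, opposite the axial allyl group. The regiodefined enolate is trapped with PhNTf2 as the seco enol triflate F6.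
- Ring-closing metathesis (second-generation Grubbs catalyst, CH2Cl2, 40 °C) between the allyl and isopropenyl groups closes ring B and delivers 17.

Step 13. Deprotonation may take place at C2 instead of C10. This would cause epimerisation of the 2β-oxygen centre or triflation on the wrong side.
- The fallback replaces enolate chemistry by reduction and elimination. It sets out from 15 and returns at 18.
- LiBH(s-Bu)3 (THF, −78 °C) should attack the ketone from the equatorial side and give the axial 1β-alcohol F7.
- Anti-periplanar dehydration of F7 (POCl3, pyridine) should remove the axial H10 rather than the hydridic H2 next to oxygen and give 18 directly.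

Step 21. Three things may go wrong: the ketyl may be protonated before the ring opens, the in-ring C1–C10 bond may break because that gives the more substituted radical, or electron transfer to the allylic ester may compete.
- The fallback moves the ring opening ahead of the acylations and uses a dissolving metal. It sets out from 23 and returns at 26.
- 23 is first converted into its dilithium dialkoxide (LiHMDS, 2 equiv) and then treated with Li in NH3–THF at −78 °C, with no further proton source.
- A quench with isoprene and solid NH4Cl keeps the product as its enolate until work-up and should give the 10β-methyl keto diol F8.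
- Selective acylation at O15 as in step 19 gives the mono-ester F9, and acylation at O19 as in step 20 gives 26.

Further compounds
F1 | step 12 | 5β-allyl ketone from 9 | C=CC[C@H]1[C@@](C)(CO[Si](c2ccccc2)(c2ccccc2)C(C)(C)C)C[C@@H](O[Si](C)(C)C(C)(C)C)C(=O)C1
F2 | step 12 | 6,7-epoxygeranyl TBDPS ether (racemic at the epoxide) | CC1(C)OC1CC/C(C)=C/CO[Si](c1ccccc1)(c1ccccc1)C(C)(C)C
F3 | step 12 | (E)-6-(TBDPS-oxy)-4-methylhex-4-enal | O=CCC/C(C)=C/CO[Si](c1ccccc1)(c1ccccc1)C(C)(C)C
F4 | step 12 | aldol of F1 and F3 (mixture at C9 and C10) | CC(C)(C)[Si](c3ccccc3)(c3ccccc3)OC/C=C(\C)CCC(O)C1[C@@H](CC=C)[C@@](C)(CO[Si](c4ccccc4)(c4ccccc4)C(C)(C)C)C[C@@H](O[Si](C)(C)C(C)(C)C)C1=O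
F5 | step 12 | (E)-9(10)-alkylidene ketone | CC(C)(C)[Si](c3ccccc3)(c3ccccc3)OC/C=C(\C)CC/C=C1\[C@@H](CC=C)[C@@](C)(CO[Si](c4ccccc4)(c4ccccc4)C(C)(C)C)C[C@@H](O[Si](C)(C)C(C)(C)C)C1=O
F6 | step 12 | seco enol triflate with 5β-allyl and 9-isopropenyl groups | CC(C)(C)[Si](c3ccccc3)(c3ccccc3)OC/C=C(\C)CC[C@@H](C(C)=C)C1=C(OS(=O)(=O)C(F)(F)F)[C@H](O[Si](C)(C)C(C)(C)C)C[C@](C)(CO[Si](c4ccccc4)(c4ccccc4)C(C)(C)C)[C@@H]1CC=C
F7 | step 13 | axial 1β-alcohol from 15 | CC(C)(C)[Si](c3ccccc3)(c3ccccc3)OC/C=C(\C)CC[C@H]1C(C)=CC[C@H]2[C@@](C)(CO[Si](c4ccccc4)(c4ccccc4)C(C)(C)C)C[C@@H](O[Si](C)(C)C(C)(C)C)[C@@H](O)[C@@H]12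
F8 | step 21 | 15,19-dihydroxylabda-7,13E-dien-2-one | OC/C=C(\C)CC[C@H]1C(C)=CC[C@H]2[C@@](C)(CO)CC(=O)C[C@]12C
F9 | step 21 | 15-(methyl succinate) of F8 | COC(=O)CCC(=O)OC/C=C(\C)CC[C@H]1C(C)=CC[C@H]2[C@@](C)(CO)CC(=O)C[C@]12C
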